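## Retrosynthetic overview

1. The target is a chalcone whose ring A carries at C-3' a 2,4,6-trisubstituted oxane (ring A cis to the phenethyl arm, 4-hydroxyphenyl trans to both). The last disconnection is the enone C=C by Claisen–Schmidt condensation (acetophenone + 4-hydroxybenzaldehyde).
2. The oxane C–H at the phenethyl carbon comes from reductive opening of a ring-A-fused 2,8-dioxabicyclo[3.3.1]nonane ketal, with hydride entering anti to the aryloxy bridge.
3. The bridged ketal comes from one flask: asymmetric Friedel–Crafts/Michael addition of 2,4-dihydroxy-6-methoxyacetophenone to an achiral 1,7-diarylhepta-4,6-dien-3-one, hemiketalisation, and acid-triggered hydroalkoxylation of the 4-hydroxystyrene.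
4. The dienone comes from aldol condensation of raspberry ketone with 4-hydroxycinnamaldehyde.
5. Ring order: all benzene rings are bought; the chroman ring and the oxane ring close together in the key step; the chroman ring is then cut open again and only the oxane remains.

Assumption: the quinidine-derived primary amine is taken to give the 5R Michael adduct in step 2; this sense is not established for this substrate, and the quinine-derived pseudoenantiomer is the drop-in replacement if the antipode forms.

## Route

Step 1
Reactants: 1 4-(4-hydroxyphenyl)butan-2-one (raspberry ketone); 2 (2E)-3-(4-hydroxyphenyl)prop-2-enal (4-hydroxycinnamaldehyde)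
Product: 3 (4E,6E)-1,7-bis(4-hydroxyphenyl)hepta-4,6-dien-3-one
Conditions: pyrrolidine (0.3 equiv), AcOH (0.3 equiv), THF, 25 °C, 24 h
Reagents that add atoms: none
Why: Amine-catalysed cross-aldol condensation in which the less substituted enamine of the methyl ketone adds to the iminium of the non-enolisable enal and pyrrolidine is eliminated, giving the conjugated E,E-dienone under thermodynamic control; free phenols are tolerated and no stereocentre is formed.

Step 2
Reactants: 3 (4E,6E)-1,7-bis(4-hydroxyphenyl)hepta-4,6-dien-3-one; 4 1-(2,4-dihydroxy-6-methoxyphenyl)ethan-1-one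
Product: 7 bridged bicyclic ketal 1-[(1S,9S,11R)-3-hydroxy-11-(4-hydroxyphenyl)-9-[2-(4-hydroxyphenyl)ethyl]-5-methoxy-8,10-dioxatricyclo[7.3.1.0(2,7)]trideca-2,4,6-trien-4-yl]ethan-1-one, via Michael adduct 5 (not isolated), via chromanol hemiketal 6 (not isolated)
Conditions: 9-amino-9-deoxy-epi-quinidine (20 mol %), CF3CO2H (40 mol %), 1,4-dioxane, 25 °C, 72 h; then CH2Cl2 (0.02 M), Amberlyst 15 (ArSO3H resin), 25 °C, 12 h
Reagents that add atoms: none
Why: Proposed new method: the chiral primary amine activates the dienone as its iminium ion, and the acetophenone adds 1,4 through C-3, the enolic carbon between its two free hydroxyls (favoured by bond fixation in the chelated 2-hydroxyacetophenone), so the ring-A-bearing stereocentre is set by the catalyst (closest known type: primary-amine-catalysed Friedel–Crafts/Michael additions of 4-hydroxycoumarin and naphthols to enones, which give cyclic hemiketals); adduct 5 closes to chromanol 6 through the non-chelated 4-OH, the sulfonic acid then protonates the 4-hydroxystyrene to a quinone-methide-type benzylic cation that the hemiketal OH captures, and because this closure is reversible the aryl group settles in the only unstrained position (exo, trans to ring A) while the ketal carbon is fixed by the bridge (closest known types: acid-mediated formation of 2,8-dioxabicyclo[3.3.1]nonanes from phenols and 2-hydroxychalcones, and acid hydroalkoxylation of 4-hydroxystyrenes); the chroman and oxane rings thus form in one operation.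

Step 3
Reactants: 7 bridged bicyclic ketal (three free phenols)
Product: 8 1-[(1S,9S,11R)-11-(4-acetoxyphenyl)-9-[2-(4-acetoxyphenyl)ethyl]-3-hydroxy-5-methoxy-8,10-dioxatricyclo[7.3.1.0(2,7)]trideca-2,4,6-trien-4-yl]ethan-1-one
Conditions: Ac2O (2.3 equiv), pyridine (5 equiv), CH2Cl2, 0 °C, 2 h
Reagents that add atoms: acetic anhydride, CC(=O)OC(C)=O
Why: Chemoselective O-acetylation (nucleophilic acyl substitution) of the two unhindered phenols, while the ring-A hydroxyl stays free because it is hydrogen-bonded to the acetyl group and flanked by the bridgehead; the acetates shut down quinone-methide ionisation of the benzylic ether in the next step, and no stereocentre is touched.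

Step 4
Reactants: 8 bis-acetate of the bridged ketal
Product: 9 1-[3-[(2R,4R,6S)-2-(4-acetoxyphenyl)-6-[2-(4-acetoxyphenyl)ethyl]oxan-4-yl]-2,4-dihydroxy-6-methoxyphenyl]ethan-1-one
Conditions: Et3SiH (5 equiv), Me3SiOTf (0.2 equiv), CH2Cl2, −78 → −40 °C, 2 h; then MeOH, sat. aq. NaHCO3
Reagents that add atoms: none
Why: Silane reduction of a ketal through its cyclic oxocarbenium ion (ionic hydrogenation, Kishi-type), in which the C–OAr bond ionises because the leaving group is a vinylogous carboxylate para to the acetyl and the cation is the alkoxy-stabilised oxane oxocarbenium; the ring relaxes to the half-chair with bulky ring A equatorial and hydride is delivered axially on the face away from the departed aryloxy bridge (net inversion), so the phenethyl group ends cis to ring A and trans to the now axial 4-acetoxyphenyl (6S), while low temperature and the acetates protect the aryl ketone and the benzylic ether.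

Step 5
Reactants: 9 oxanyl acetophenone bis-acetate; 10 4-hydroxybenzaldehyde (4 equiv)
Product: 11 (2E)-1-[2,4-dihydroxy-3-[(2R,4R,6S)-2-(4-hydroxyphenyl)-6-[2-(4-hydroxyphenyl)ethyl]oxan-4-yl]-6-methoxyphenyl]-3-(4-hydroxyphenyl)prop-2-en-1-one (CNP0215517.2)
Conditions: KOH (50 % aq, 20 equiv), EtOH, 25 °C, 48 h, Ar; then 1 M HCl to pH 5, 0 °C
Reagents that add atoms: none
Why: Claisen–Schmidt aldol condensation in which KOH also saponifies both aryl acetates in the same flask and E1cB dehydration gives the E-enone; the oxane stereocentres are not enolisable, and cold mild acidification avoids flavanone closure and acid epimerisation at the benzylic ether carbon.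

## Compound list

1 | 4-(4-hydroxyphenyl)butan-2-one (raspberry ketone) | CC(=O)CCc1ccc(O)cc1 | starting material
2 | (2E)-3-(4-hydroxyphenyl)prop-2-enal | O=C/C=C/c1ccc(O)cc1 | starting material
3 | (4E,6E)-1,7-bis(4-hydroxyphenyl)hepta-4,6-dien-3-one | O=C(CCc1ccc(O)cc1)/C=C/C=C/c1ccc(O)cc1 | intermediate
4 | 1-(2,4-dihydroxy-6-methoxyphenyl)ethan-1-one | COc1cc(O)cc(O)c1C(C)=O | starting material
5 | (5R,6E)-5-(3-acetyl-2,6-dihydroxy-4-methoxyphenyl)-1,7-bis(4-hydroxyphenyl)hept-6-en-3-one | COc1cc(O)c([C@H](CC(=O)CCc2ccc(O)cc2)/C=C/c2ccc(O)cc2)c(O)c1C(C)=O | intermediate (not isolated)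
6 | 1-[(2S,4R)-2,5-dihydroxy-2-[2-(4-hydroxyphenyl)ethyl]-4-[(E)-2-(4-hydroxyphenyl)ethenyl]-7-methoxy-3,4-dihydro-2H-chromen-6-yl]ethan-1-one | COc1cc2c(c(O)c1C(C)=O)[C@@H](/C=C/c1ccc(O)cc1)C[C@](O)(CCc1ccc(O)cc1)O2 | intermediate (not isolated)
7 | 1-[(1S,9S,11R)-3-hydroxy-11-(4-hydroxyphenyl)-9-[2-(4-hydroxyphenyl)ethyl]-5-methoxy-8,10-dioxatricyclo[7.3.1.0(2,7)]trideca-2,4,6-trien-4-yl]ethan-1-one (ring-A-fused 2,8-dioxabicyclo[3.3.1]nonane; aryl exo, trans to ring A) | COc1cc2c(c(O)c1C(C)=O)[C@H]1C[C@H](c3ccc(O)cc3)O[C@](CCc3ccc(O)cc3)(C1)O2 | intermediate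
8 | 1-[(1S,9S,11R)-11-(4-acetoxyphenyl)-9-[2-(4-acetoxyphenyl)ethyl]-3-hydroxy-5-methoxy-8,10-dioxatricyclo[7.3.1.0(2,7)]trideca-2,4,6-trien-4-yl]ethan-1-one | COc1cc2c(c(O)c1C(C)=O)[C@H]1C[C@H](c3ccc(OC(C)=O)cc3)O[C@](CCc3ccc(OC(C)=O)cc3)(C1)O2 | intermediate
9 | 1-[3-[(2R,4R,6S)-2-(4-acetoxyphenyl)-6-[2-(4-acetoxyphenyl)ethyl]oxan-4-yl]-2,4-dihydroxy-6-methoxyphenyl]ethan-1-one | COc1cc(O)c([C@@H]2C[C@H](CCc3ccc(OC(C)=O)cc3)O[C@@H](c3ccc(OC(C)=O)cc3)C2)c(O)c1C(C)=O | intermediate
10 | 4-hydroxybenzaldehyde | O=Cc1ccc(O)cc1 | starting material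
11 | (2E)-1-[2,4-dihydroxy-3-[(2R,4R,6S)-2-(4-hydroxyphenyl)-6-[2-(4-hydroxyphenyl)ethyl]oxan-4-yl]-6-methoxyphenyl]-3-(4-hydroxyphenyl)prop-2-en-1-one | COc1cc(O)c([C@@H]2C[C@H](CCc3ccc(O)cc3)O[C@@H](c3ccc(O)cc3)C2)c(O)c1C(=O)/C=C/c1ccc(O)cc1 | target

## Step count and risks

Total steps: 5. Longest linear sequence: 5 steps (1 or 2 → 11); 4 and 10 enter as purchased partners.

Three steps most likely to fail:

Step 2 (key cascade). The risks are low turnover or low ee with a push–pull dienone and a hindered acylphloroglucinol, competing attack through ring-A C-5 (that regioisomer would be removed by chromatography at 7), and 1,6-addition. Fallback: set out again from 3 (with 4) without chiral control, using pyrrolidine (20 mol %)/AcOH in dioxane and then Amberlyst 15. This gives the racemic bridged ketal, a 1:1 mixture of 7 and the mirror-image ketal F1. The two are separated by preparative supercritical-fluid chromatography on an immobilised amylose tris(3,5-dimethylphenylcarbamate) phase, and 7 rejoins the route at step 3.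

Step 4 (reductive ketal opening). The facial selectivity rests on a conformational argument in which the hydride enters syn to the pseudoaxial aryl group, so the epimer at the phenethyl carbon is a real possibility; the wrong C–O bond may also cleave. Fallback: set out from 8. BF3·OEt2 (0.1 equiv) and PhSH (3 equiv) in CH2Cl2 at −40 °C open the bridge to the S-phenyl monothioketal F2 (ring-A phenol released; the anomer is immaterial). Bu3SnH with azobisisobutyronitrile in toluene at 90 °C then replaces sulfur by hydrogen through the anomeric oxanyl radical, which takes hydrogen axially in the chair that keeps ring A equatorial. This radical route is free of ion pairing and arrives at 9.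

Step 5 (Claisen–Schmidt with both partners as phenoxides). The condensation may be sluggish and low-yielding because the aldehyde phenoxide is a poor electrophile. Fallback: set out from 9 and condense under the same KOH conditions with 4-(prop-2-enyloxy)benzaldehyde (C=CCOc1ccc(C=O)cc1, purchased), which is a normal electrophile, to give the allyl ether F3. The allyl group is then removed under neutral conditions with Pd(PPh3)4 (5 mol %) and morpholine in THF at 25 °C (π-allyl transfer to the amine), arriving at 11.

## Further compounds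

F1 | step 2 | 1-[(1R,9R,11S)-3-hydroxy-11-(4-hydroxyphenyl)-9-[2-(4-hydroxyphenyl)ethyl]-5-methoxy-8,10-dioxatricyclo[7.3.1.0(2,7)]trideca-2,4,6-trien-4-yl]ethan-1-one (enantiomer of 7) | COc1cc2c(c(O)c1C(C)=O)[C@@H]1C[C@@H](c3ccc(O)cc3)O[C@@](CCc3ccc(O)cc3)(C1)O2
F2 | step 4 | 1-[3-[(2R,4S,6R)-2-(4-acetoxyphenyl)-6-[2-(4-acetoxyphenyl)ethyl]-6-(phenylsulfanyl)oxan-4-yl]-2,4-dihydroxy-6-methoxyphenyl]ethan-1-one (axial-sulfur anomer drawn) | COc1cc(O)c([C@@H]2C[C@@](CCc3ccc(OC(C)=O)cc3)(Sc3ccccc3)O[C@@H](c3ccc(OC(C)=O)cc3)C2)c(O)c1C(C)=O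
F3 | step 5 | (2E)-1-[2,4-dihydroxy-3-[(2R,4R,6S)-2-(4-hydroxyphenyl)-6-[2-(4-hydroxyphenyl)ethyl]oxan-4-yl]-6-methoxyphenyl]-3-[4-(prop-2-enyloxy)phenyl]prop-2-en-1-one | COc1cc(O)c([C@@H]2C[C@H](CCc3ccc(O)cc3)O[C@@H](c3ccc(O)cc3)C2)c(O)c1C(=O)/C=C/c1ccc(OCC=C)cc1
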